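## Retrosynthetic overview
1. There is one strategic disconnection, the C1–O acyl bond. It gives a quinic acid derivative with only the tertiary 1-OH free, plus an activated, phenol-protected caffeic acid.
2. All four ring stereocentres come from (−)-quinic acid (chiral pool), and the E-alkene comes from caffeic acid. No stereocentre is created or broken in the route.
3. One step differentiates the four OH groups and the CO2H. The 5-OH and CO2H are tied as a γ-lactone and the cis-3,4-diol as an acetonide.
4. No ring of the target is built, since the cyclohexane and arene are purchased. The two temporary rings (lactone and dioxolane) form together in step 1 and open together in step 5.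
5. The catechol is masked as a diacetate, so the acetates, acetonide and lactone all fall in one aqueous acid step.

Assumption: IUPAC quinic acid numbering is used. The target SMILES has 1-O, 3-OH and 4-OH on one ring face, 5-OH and CO2H on the other, and C3 and C5 both R, which is the natural (−)-quinic acid series.

## Route

**Step 1**
Reactants: 1, (−)-quinic acid [(1S,3R,4S,5R)-1,3,4,5-tetrahydroxycyclohexane-1-carboxylic acid]
Product: 2, 3,4-O-isopropylidene-1,5-quinide. This is the quinic acid γ-lactone between CO2H and O-5 (6-oxabicyclo[3.2.1]octan-7-one core) with the cis-3,4-diol as acetonide and the bridgehead 1-OH free.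
Conditions: 2,2-dimethoxypropane (3 equiv), p-TsOH·H2O (5 mol %), acetone, reflux, 2–4 h; then Et3N quench
Reagents that add atoms: 2,2-dimethoxypropane, COC(C)(C)OC
Why: This is acid-catalysed transketalisation plus intramolecular Fischer lactonisation under thermodynamic control; only the cis-3,4-diol can close a dioxolane and only the 5-OH is cis to CO2H, so the tertiary 1-OH alone stays free and no C–O bond at a stereocentre is broken.

**Step 2**
Reactants: 3, (E)-caffeic acid
Product: 4, (E)-3,4-diacetoxycinnamic acid
Conditions: Ac2O (3 equiv), pyridine, cat. DMAP, 0 °C → rt; then ice/1 M HCl work-up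
Reagents that add atoms: acetic anhydride, CC(=O)OC(C)=O
Why: This is nucleophile-catalysed O-acetylation of both phenols; any mixed anhydride at the carboxyl is hydrolysed in the aqueous work-up and the E-alkene is untouched.

**Step 3**
Reactants: 4, (E)-3,4-diacetoxycinnamic acid
Product: 5, (E)-3,4-diacetoxycinnamoyl chloride (used crude)
Conditions: (COCl)2 (1.5 equiv), cat. DMF, CH2Cl2, 0 °C → rt; concentrate
Reagents that add atoms: oxalyl chloride, O=C(Cl)C(=O)Cl
Why: This is DMF-catalysed (Vilsmeier-type) acid chloride formation, mild enough that the aryl acetates and the E-enoate survive.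

**Step 4**
Reactants: 2, 3,4-O-isopropylidene-1,5-quinide; 5, (E)-3,4-diacetoxycinnamoyl chloride (1.3–1.5 equiv)
Product: 6, 1-O-[(E)-3,4-diacetoxycinnamoyl]-3,4-O-isopropylidene-1,5-quinide
Conditions: DMAP (0.2–0.5 equiv), pyridine/CH2Cl2, 0 °C → rt, 12–24 h
Reagents that add atoms: none beyond 5
Why: This is DMAP-catalysed acylation through the acylpyridinium at the only free OH, which is an exposed bridgehead tertiary alcohol; the C1–O bond is not broken, so C1 is retained, and the lactone, acetonide and aryl acetates are inert to these conditions.

**Step 5**
Reactants: 6, the fully protected ester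
Product: 7, 1-O-caffeoylquinic acid (target)
Conditions: THF/1 M aq HCl (about 1:3), degassed, Ar, dark, rt, 5–10 d (HPLC monitoring); NaCl, EtOAc extraction; recrystallise from H2O or purify on C18
Reagents that add atoms: water, O (its OH ends up in the CO2H on lactone opening)
Why: This is acid-catalysed global hydrolysis (acetal cleavage plus A_AC2 cleavage of the aryl acetates and the strained γ-lactone), which outruns hydrolysis of the hindered, conjugated tertiary cinnamate; acid avoids the acyl migration and catechol oxidation seen in base, and no stereocentre C–O bond is cleaved.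

Mass balance for step 5: 6 (C23H24O10) + 4 H2O → 7 (C16H18O9) + acetone + 2 AcOH.

## Compound list
1 | (−)-quinic acid | O[C@]1(C(=O)O)C[C@@H](O)[C@H](O)[C@H](O)C1 | starting material
2 | 3,4-O-isopropylidene-1,5-quinide | O[C@]1(C(=O)O2)C[C@@H]2[C@H](O3)[C@H](OC3(C)C)C1 | intermediate
3 | (E)-caffeic acid | OC(=O)/C=C/c1ccc(O)c(O)c1 | starting material
4 | (E)-3,4-diacetoxycinnamic acid | OC(=O)/C=C/c1ccc(OC(C)=O)c(OC(C)=O)c1 | intermediate
5 | (E)-3,4-diacetoxycinnamoyl chloride | ClC(=O)/C=C/c1ccc(OC(C)=O)c(OC(C)=O)c1 | intermediate
6 | 1-O-[(E)-3,4-diacetoxycinnamoyl]-3,4-O-isopropylidene-1,5-quinide | O=C(/C=C/c1ccc(OC(C)=O)c(OC(C)=O)c1)O[C@]1(C(=O)O2)C[C@@H]2[C@H](O3)[C@H](OC3(C)C)C1 | intermediate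
7 | 1-O-caffeoylquinic acid | O=C(/C=C/c1ccc(O)c(O)c1)O[C@]1(C(=O)O)C[C@@H](O)[C@H](O)[C@H](O)C1 | target

## Summary
Total steps: 5.
Longest linear sequence: 4 (3 → 4 → 5 → 6 → 7). The quinic acid branch is 3 steps (1 → 2 → 6 → 7).

Steps most likely to fail:
1. **Step 5.** The risks are slow or incomplete lactone opening and partial loss of the caffeoyl ester.
   - Fallback: abandon the lactone as a mask.
   - Open 2 with allyl alcohol/alkoxide to allyl 3,4-O-isopropylidenequinate and protect the 5-OH as its Alloc carbonate.
   - Acylate the 1-OH with di-O-allylcaffeoyl chloride.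
   - Remove all allyl groups with Pd(PPh3)4 and a scavenger under neutral conditions, then cleave the acetonide with brief aqueous TFA.
2. **Step 4.** The risks are sluggish acylation of the tertiary OH and acetyl transfer from the aryl acetates.
   - Fallback: change the bond formed.
   - Heat 2 with Meldrum's acid in toluene to give the 1-O-malonyl half ester.
   - Run a Knoevenagel–Doebner condensation with 3,4-dihydroxybenzaldehyde (pyridine, cat. piperidine) to build the E-caffeate on the quinide without phenol protection, then hydrolyse in acid.
3. **Step 3.** The risk is decomposition or poor quality of the acid chloride.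
   - Fallback: acylate 2 with acryloyl chloride, which is small and reactive.
   - Install the arene by Mizoroki–Heck coupling with 4-iodo-1,2-diacetoxybenzene (Pd(OAc)2, P(o-tol)3, Et3N). This also gives 6, E-selectively.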